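The readings stem from a simulated flask for an exercise, noise included.

A leftover comes first. If each starting material consumes one coupling partner, gamma's 0.400 M of coupling partner against 0.50 M of starting material must leave a remainder, however long the flask stands. That remainder, 20.0% of the charge, I call the stranded share: one minus coupling partner over starting material, while that ratio is below one. The crossing lies at equal charges. Above it, on the same count, no remainder is owed and conversion goes on with the clock, as a decay does with its time constant; below it coupling partner is the limiting reagent, and its charge caps the conversion. Theta, at a ratio of 1.30, stands above the crossing.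

| setting | Thursday's | Friday's | Monday's | theta | gamma |
|---|---|---|---|---|---|
| starting material | 0.50 M | 0.50 M | 0.50 M | 0.50 M | 0.50 M |
| coupling partner | 0.65 M | 0.65 M | 0.60 M | 0.650 M | 0.400 M |
| second reagent | 0.65 M | 0.65 M | 0.65 M | 0.650 M | 0.650 M |
| third reagent | 0.26 M | 0.71 M | 0.30 M | 0.300 M | 1.00 M |
| temperature | 114 °C | 122 °C | 114 °C | 110 °C | 125 °C |
| remark | run made earlier | run made earlier | run made earlier |  |  |
| time |  |  |  | 20 h | 20 h |

| run | time / h | target / % | starting material / % |
|---|---|---|---|
| Thursday's | 4.00 | 10.2 | 39.8 |
| Thursday's | 8.00 | 15.6 | 19.2 |
| Thursday's | 10.0 | 15.5 | 16.5 |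
| Thursday's | 15.0 | 13.0 | 8.6 |
| Friday's | 1.00 | 3.2 | 56.0 |
| Friday's | 3.00 | 14.0 | 28.3 |
| Friday's | 6.00 | 20.0 | 12.2 |
| Friday's | 8.00 | 20.1 | 8.9 |
| Monday's | 1.00 | 0 | 73.0 |
| Monday's | 2.50 | 5.4 | 53.2 |
| Monday's | 6.00 | 13.4 | 29.3 |
| Monday's | 15.0 | 17.3 | 10.9 |

(scatter of a reading: 1 percentage point)



* which of the two ends with the higher amount of target, in percent of the starting material charged ("neither" if they lie within 2 percentage points) (theta / gamma / neither)
* target at the end, in percent of the starting material charged, theta
* target at the end, in percent of the starting material charged, gamma

Two chemists read these runs differently. The first holds that target follows conversion. Friday's run gave 20.1% of target at 91.1% conversion, a share of 22.1%. Thursday's run had converted 91.4% by 15.0 h, so theta, a little cooler but given 20 h, should stand near there and approach Friday's target. Gamma, with its stranded share, then reaches about 17.7% at that same share, so the first chemist expects theta to win.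

The second chemist, who made the forecast, answers with Thursday's run. At nearly the conversion of Friday's, Thursday's run held 13.0% of target, by my reckoning a share of 14.2%, after the 15.6% read at 8.00 h. The forecast takes theta's target to slip as Thursday's did, and it reads Monday's late target, against Thursday's fall, as a sign that excess coupling partner destroys target, which would spare gamma. It gives 14.5% for theta and 18.5% for gamma, so gamma ends higher. In its words: “Gamma is probably higher, but not by much.”

The flask gives 17.5% for theta and 22.7% for gamma, so gamma ends higher by 5.2 percentage points.

    starting material + coupling partner → intermediate A (k = 0.00640 M⁻¹ min⁻¹, Ea = 109 kJ mol⁻¹)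
    second reagent + intermediate A → intermediate B (k = 0.00330 M⁻¹ min⁻¹, Ea = 87.0 kJ mol⁻¹)
    third reagent + intermediate B → target (k = 0.130 M⁻¹ min⁻¹, Ea = 63.0 kJ mol⁻¹)
    target ⇌ isomer of the product (K = 3.00, k = 0.00450 min⁻¹, Ea = 130 kJ mol⁻¹, ΔH = −21.0 kJ mol⁻¹)
    (constants at 110 °C)

At the end theta still holds 26.8% as intermediate A, more than gamma's 4.08%. Gamma's starting material stands at 21%, against a stranded share of 20.0%. At 0.301 M of coupling partner the stranded share is 39.8%, and gamma's target has moved by 5 points, against the gap of 5.2 points; that is the region left to the first chemist's view. Theta's neighbour with 0.30 M of starting material has a stranded share of 0%; it still held 3.78% of starting material at 20.0 h, with 22.8% of target.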